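**Plan**

- Retrosynthesis: the lactone Cα–CH2 bond to ring B is cut first (enolate benzylation). The lactone is then traced to a succinate imide alkylated by a ring C benzylic bromide. Next the C2–C3 bond of the dihydrobenzofuran is cut, and in the other half the C1–C2 bond of the ring A/B propane-1,3-diol (anti aldol).
- Enabling feature: C3 of the dihydrobenzofuran carries the hydroxymethyl group and ring C, so it is a masked α-carbon of an arylacetic ester. C2 is a benzylic ether carbon between O1 and ring D. The C2–C3 bond therefore maps onto carbene insertion into the OCH2 group of an ortho-benzyloxy aryldiazoacetate.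
- Forward: 5-bromo-2-hydroxy-3-methoxybenzaldehyde gives one arylacetic acid (5) that serves rings B and C; vanillin gives one silylated aldehyde (7) that serves rings A and D.
- Order: the furan ring closes first (step 10), the lactone second (step 17), the two halves are joined by alkylation (step 24), and all silyl groups are removed last (step 25).
- Stereochemistry: C2 of the dihydrobenzofuran comes from the chiral rhodium carboxylate and C3 from equilibration to trans. Lactone Cβ comes from an (R)-oxazolidinone alkylation and Cα from trans alkylation of the lactone enolate. C1 and C2 of the diol come from an (S)-oxazolidinone magnesium anti aldol.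

Key step: step 10

Assumption: the sense of induction of Rh2(R-PTTL)4 in step 10 (2S) and of the chelated magnesium enolate in step 19 (2R,3S with the S auxiliary) is taken from the behaviour of close analogues; if either were reversed, the mirror-image catalyst or auxiliary would be used with no other change.

**Route**

Step 1
Reactants: 1 5-bromo-2-hydroxy-3-methoxybenzaldehyde
Product: 2 5-bromo-3-methoxy-2-[(triisopropylsilyl)oxy]benzaldehyde
Conditions: i-Pr3SiCl, imidazole, DMAP (cat.), DMF, rt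
Reagents that add atoms: chlorotriisopropylsilane, CC(C)[Si](Cl)(C(C)C)C(C)C
Why: Silyl ether formation on the acidic phenol gives a triisopropylsilyl group that should withstand the ylide, the aqueous acid and the chlorite of the next two steps and later serves as the lasting protecting group of the ring B phenol.

Step 2
Reactants: 2 5-bromo-3-methoxy-2-[(triisopropylsilyl)oxy]benzaldehyde
Product: 3 [4-bromo-2-methoxy-6-(2-methoxyethenyl)phenoxy]triisopropylsilane (E/Z mixture)
Conditions: MeOCH2PPh3Cl, KN(SiMe3)2, THF, 0 °C → rt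
Reagents that add atoms: (methoxymethyl)triphenylphosphonium chloride, COC[P+](c1ccccc1)(c1ccccc1)c1ccccc1.[Cl-]
Why: Wittig methoxymethylenation adds the single carbon needed for the arylacetic acid as an enol ether of irrelevant geometry, and the non-nucleophilic silylamide base leaves the aryl silyl ether and the aryl bromide alone.

Step 3
Reactants: 3 [4-bromo-2-methoxy-6-(2-methoxyethenyl)phenoxy]triisopropylsilane
Product: 5 2-{5-bromo-3-methoxy-2-[(triisopropylsilyl)oxy]phenyl}acetic acid, via arylacetaldehyde 4 (not isolated)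
Conditions: 2 M HCl, THF, 45 °C; then NaH2PO4, 2-methyl-2-butene, NaClO2, t-BuOH–H2O, 0 °C → rt
Reagents that add atoms: water, O; sodium chlorite, [Na+].[O-]Cl=O
Why: Acid hydrolysis of the enol ether releases the air-sensitive arylacetaldehyde, which is oxidised at once under Pinnick conditions, the aryl silyl ether being stable to dilute acid and the alkene scavenger keeping hypochlorous acid away from the electron-rich ring.

Step 4
Reactants: 6 vanillin (4-hydroxy-3-methoxybenzaldehyde)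
Product: 7 3-methoxy-4-[(triisopropylsilyl)oxy]benzaldehyde
Conditions: i-Pr3SiCl, imidazole, DMF, rt
Reagents that add atoms: chlorotriisopropylsilane, CC(C)[Si](Cl)(C(C)C)C(C)C
Why: Silyl ether formation protects the phenol that becomes the 4-hydroxyl of rings A and D with a group that keeps the ring electron-rich and is removed by fluoride at the end.

Step 5
Reactants: 7 3-methoxy-4-[(triisopropylsilyl)oxy]benzaldehyde
Product: 8 {3-methoxy-4-[(triisopropylsilyl)oxy]phenyl}methanol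
Conditions: NaBH4, THF–MeOH, 0 °C
Reagents that add atoms: none
Why: Chemoselective borohydride reduction of the aldehyde gives the benzylic alcohol needed as the Mitsunobu partner without touching the silyl ether.

Step 6
Reactants: 5 2-{5-bromo-3-methoxy-2-[(triisopropylsilyl)oxy]phenyl}acetic acid
Product: 9 methyl 2-{5-bromo-3-methoxy-2-[(triisopropylsilyl)oxy]phenyl}acetate
Conditions: Me3SiCHN2, toluene–MeOH, 0 °C
Reagents that add atoms: (trimethylsilyl)diazomethane, C[Si](C)(C)C=[N+]=[N-]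
Why: Methylation of the carboxylic acid with trimethylsilyldiazomethane is a neutral esterification that cannot disturb the aryl silyl ether.

Step 7
Reactants: 9 methyl 2-{5-bromo-3-methoxy-2-[(triisopropylsilyl)oxy]phenyl}acetate
Product: 10 methyl 2-(5-bromo-2-hydroxy-3-methoxyphenyl)acetate
Conditions: Bu4NF, AcOH, THF, 0 °C
Reagents that add atoms: none
Why: Fluoride cleavage of the aryl silyl ether, buffered with acetic acid so that the phenoxide is protonated before it can lactonise onto the ester, frees the ring C phenol for attachment of ring D.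

Step 8
Reactants: 10 methyl 2-(5-bromo-2-hydroxy-3-methoxyphenyl)acetate; 8 {3-methoxy-4-[(triisopropylsilyl)oxy]phenyl}methanol
Product: 11 methyl 2-[5-bromo-3-methoxy-2-({3-methoxy-4-[(triisopropylsilyl)oxy]phenyl}methoxy)phenyl]acetate
Conditions: PPh3, DIAD, THF, 0 °C → rt
Reagents that add atoms: none
Why: Mitsunobu etherification joins the phenol and the primary benzylic alcohol under neutral conditions in which the silyl ether, the ester and the aryl bromide are inert, and no stereocentre is involved.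

Step 9
Reactants: 11 methyl 2-[5-bromo-3-methoxy-2-({3-methoxy-4-[(triisopropylsilyl)oxy]phenyl}methoxy)phenyl]acetate
Product: 12 methyl 2-[5-bromo-3-methoxy-2-({3-methoxy-4-[(triisopropylsilyl)oxy]phenyl}methoxy)phenyl]-2-diazoacetate
Conditions: p-ABSA, DBU, MeCN, 0 °C → rt
Reagents that add atoms: 4-acetamidobenzenesulfonyl azide, CC(=O)Nc1ccc(cc1)S(=O)(=O)N=[N+]=[N-]
Why: Regitz diazo transfer to the activated benzylic methylene of an arylacetate is the standard entry to aryldiazoacetates and runs under an amidine base that does not cleave the silyl ether.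

Step 10
Reactants: 12 methyl 2-[5-bromo-3-methoxy-2-({3-methoxy-4-[(triisopropylsilyl)oxy]phenyl}methoxy)phenyl]-2-diazoacetate
Product: 14 methyl (2S,3S)-5-bromo-7-methoxy-2-{3-methoxy-4-[(triisopropylsilyl)oxy]phenyl}-2,3-dihydro-1-benzofuran-3-carboxylate (trans), via cis ester 13 (not isolated)
Conditions: dirhodium tetrakis[N-phthaloyl-(R)-tert-leucinate] Rh2(R-PTTL)4 (1 mol %), toluene, −60 °C; then DBU, 40 °C
Reagents that add atoms: none
Why: The divalent rhodium carboxylate expels dinitrogen from 12 to give a donor/acceptor rhodium carbene, which inserts into one of the two enantiotopic benzylic ether C–H bonds in a concerted, asynchronous step with hydride-transfer character; the closest known reaction is the enantioselective intramolecular C–H insertion of ortho-benzyloxy aryldiazoacetates to 2-aryl-2,3-dihydrobenzofuran-3-carboxylates. The furan ring closes by 1,5 insertion through a five-membered transition state, the new C2–C3 bond joining the carbene carbon to the ether carbon while O1–C2 and C3–C3a are already in place. C2 is set by the chiral phthaloyl-tert-leucinate ligand sphere, which tells the two benzylic hydrogens apart, and the R-configured catalyst is chosen to give 2S. C3 is formed cis (13) under kinetic control and is then equilibrated by DBU through the ester enolate to the more stable trans ester 14 without touching C2. The step needs site selectivity for the ether methylene over cyclopropanation of ring D, over the methoxy and silyl C–H bonds and over the aryl bromide; the ortho tether places only this methylene within reach of a five-membered transition state, and the ether oxygen together with the electron-rich silyloxy ring D activates it toward the electrophilic carbene.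

Step 11
Reactants: 14 methyl (2S,3S)-5-bromo-7-methoxy-2-{3-methoxy-4-[(triisopropylsilyl)oxy]phenyl}-2,3-dihydro-1-benzofuran-3-carboxylate
Product: 15 [(2S,3R)-5-bromo-7-methoxy-2-{3-methoxy-4-[(triisopropylsilyl)oxy]phenyl}-2,3-dihydro-1-benzofuran-3-yl]methanol
Conditions: i-Bu2AlH, toluene–CH2Cl2, −78 → 0 °C
Reagents that add atoms: none
Why: Hydride reduction of the ester with the aluminium hydride at low temperature should give the primary alcohol without epimerisation or ring opening, and from here C3 is no longer enolisable.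

Step 12
Reactants: 15 [(2S,3R)-5-bromo-7-methoxy-2-{3-methoxy-4-[(triisopropylsilyl)oxy]phenyl}-2,3-dihydro-1-benzofuran-3-yl]methanol
Product: 16 (2S,3R)-5-bromo-7-methoxy-2-{3-methoxy-4-[(triisopropylsilyl)oxy]phenyl}-3-{[(triisopropylsilyl)oxy]methyl}-2,3-dihydro-1-benzofuran
Conditions: i-Pr3SiCl, imidazole, DMF, rt
Reagents that add atoms: chlorotriisopropylsilane, CC(C)[Si](Cl)(C(C)C)C(C)C
Why: Silyl ether formation with the triisopropylsilyl group, chosen because it survives the acid-catalysed lactonisation of step 17, masks the primary alcohol.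

Step 13
Reactants: 16 (2S,3R)-5-bromo-7-methoxy-2-{3-methoxy-4-[(triisopropylsilyl)oxy]phenyl}-3-{[(triisopropylsilyl)oxy]methyl}-2,3-dihydro-1-benzofuran
Product: 18 [(2S,3R)-7-methoxy-2-{3-methoxy-4-[(triisopropylsilyl)oxy]phenyl}-3-{[(triisopropylsilyl)oxy]methyl}-2,3-dihydro-1-benzofuran-5-yl]methanol, via aldehyde 17 (not isolated)
Conditions: n-BuLi, THF, −78 °C; DMF, −78 → 0 °C; then MeOH, NaBH4, 0 °C
Reagents that add atoms: N,N-dimethylformamide, CN(C)C=O
Why: Bromine–lithium exchange is much faster than deprotonation at −78 °C, the aryllithium is formylated by DMF (Bouveault aldehyde synthesis) and the aldehyde is reduced in the same flask by borohydride to the benzylic alcohol.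

Step 14
Reactants: 18 [(2S,3R)-7-methoxy-2-{3-methoxy-4-[(triisopropylsilyl)oxy]phenyl}-3-{[(triisopropylsilyl)oxy]methyl}-2,3-dihydro-1-benzofuran-5-yl]methanol
Product: 19 (2S,3R)-5-(bromomethyl)-7-methoxy-2-{3-methoxy-4-[(triisopropylsilyl)oxy]phenyl}-3-{[(triisopropylsilyl)oxy]methyl}-2,3-dihydro-1-benzofuran
Conditions: CBr4, PPh3, 2,6-lutidine, CH2Cl2, 0 °C
Reagents that add atoms: tetrabromomethane, BrC(Br)(Br)Br
Why: Appel bromination converts the primary benzylic alcohol into the bromide under essentially neutral conditions that leave the silyl ethers and the benzylic ether of the furan ring intact.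

Step 15
Reactants: 20 4-(tert-butoxy)-4-oxobutanoic acid (mono-tert-butyl succinate); 21 (4R)-4-benzyl-1,3-oxazolidin-2-one
Product: 23 tert-butyl 4-[(4R)-4-benzyl-2-oxo-1,3-oxazolidin-3-yl]-4-oxobutanoate, via mixed pivalic anhydride 22 (not isolated)
Conditions: t-BuCOCl, Et3N, THF, −20 °C; then 21, LiCl, rt
Reagents that add atoms: none
Why: N-Acylation of the oxazolidinone through the mixed pivalic anhydride, assisted by LiCl, gives the succinate imide without touching the tert-butyl ester.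

Step 16
Reactants: 23 tert-butyl 4-[(4R)-4-benzyl-2-oxo-1,3-oxazolidin-3-yl]-4-oxobutanoate; 19 (2S,3R)-5-(bromomethyl)-7-methoxy-2-{3-methoxy-4-[(triisopropylsilyl)oxy]phenyl}-3-{[(triisopropylsilyl)oxy]methyl}-2,3-dihydro-1-benzofuran
Product: 24 tert-butyl (3R)-4-[(4R)-4-benzyl-2-oxo-1,3-oxazolidin-3-yl]-3-{[(2S,3R)-7-methoxy-2-{3-methoxy-4-[(triisopropylsilyl)oxy]phenyl}-3-{[(triisopropylsilyl)oxy]methyl}-2,3-dihydro-1-benzofuran-5-yl]methyl}-4-oxobutanoate
Conditions: NaN(SiMe3)2, THF, −78 °C; then 19, −78 → −40 °C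
Reagents that add atoms: none
Why: Evans asymmetric alkylation, in which the imide methylene is deprotonated selectively to the chelated Z sodium enolate and the benzylic bromide enters from the face opposite the benzyl group of the (R)-auxiliary, sets the 3R centre that becomes Cβ of the lactone.

Step 17
Reactants: 24 tert-butyl (3R)-4-[(4R)-4-benzyl-2-oxo-1,3-oxazolidin-3-yl]-3-{[(2S,3R)-7-methoxy-2-{3-methoxy-4-[(triisopropylsilyl)oxy]phenyl}-3-{[(triisopropylsilyl)oxy]methyl}-2,3-dihydro-1-benzofuran-5-yl]methyl}-4-oxobutanoate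
Product: 26 (4R)-4-{[(2S,3R)-7-methoxy-2-{3-methoxy-4-[(triisopropylsilyl)oxy]phenyl}-3-{[(triisopropylsilyl)oxy]methyl}-2,3-dihydro-1-benzofuran-5-yl]methyl}oxolan-2-one, via hydroxy ester 25 (not isolated)
Conditions: LiBH4, MeOH (1 equiv), THF, 0 °C; then p-TsOH·H2O (cat.), toluene, 50 °C
Reagents that add atoms: none
Why: LiBH4 reduces the exocyclic imide carbonyl selectively and releases the auxiliary, and the resulting γ-hydroxy tert-butyl ester closes to the γ-lactone on mild acid catalysis (lactonisation) without affecting the stereocentre.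

Step 18
Reactants: 5 2-{5-bromo-3-methoxy-2-[(triisopropylsilyl)oxy]phenyl}acetic acid; 27 (4S)-4-benzyl-1,3-oxazolidin-2-one
Product: 29 (4S)-4-benzyl-3-(2-{5-bromo-3-methoxy-2-[(triisopropylsilyl)oxy]phenyl}acetyl)-1,3-oxazolidin-2-one, via mixed pivalic anhydride 28 (not isolated)
Conditions: t-BuCOCl, Et3N, THF, −20 °C; then 27, LiCl, rt
Reagents that add atoms: none
Why: N-Acylation of the (S)-oxazolidinone through the mixed pivalic anhydride gives the arylacetyl imide under conditions too mild to form a ketene or to cleave the silyl ether.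

Step 19
Reactants: 29 (4S)-4-benzyl-3-(2-{5-bromo-3-methoxy-2-[(triisopropylsilyl)oxy]phenyl}acetyl)-1,3-oxazolidin-2-one; 7 3-methoxy-4-[(triisopropylsilyl)oxy]benzaldehyde
Product: 31 (4S)-4-benzyl-3-[(2R,3S)-2-{5-bromo-3-methoxy-2-[(triisopropylsilyl)oxy]phenyl}-3-hydroxy-3-{3-methoxy-4-[(triisopropylsilyl)oxy]phenyl}propanoyl]-1,3-oxazolidin-2-one, via trimethylsilyl ether 30 (not isolated)
Conditions: MgCl2 (0.3 equiv), Et3N, Me3SiCl, EtOAc, rt; then CF3CO2H (cat.), MeOH, rt
Reagents that add atoms: none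
Why: In this magnesium chloride-catalysed direct anti aldol addition of an N-acyloxazolidinone to a non-enolisable aromatic aldehyde, soft enolisation gives the chelated Z magnesium enolate, the aldehyde adds on the face opposite the benzyl group of the (S)-auxiliary through a boat-like transition state to give the 2R,3S anti adduct, silylation of the aldolate drives the equilibrium and the trimethylsilyl ether is cleaved by acidic methanol.

Step 20
Reactants: 31 (4S)-4-benzyl-3-[(2R,3S)-2-{5-bromo-3-methoxy-2-[(triisopropylsilyl)oxy]phenyl}-3-hydroxy-3-{3-methoxy-4-[(triisopropylsilyl)oxy]phenyl}propanoyl]-1,3-oxazolidin-2-one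
Product: 32 (1S,2S)-2-{5-bromo-3-methoxy-2-[(triisopropylsilyl)oxy]phenyl}-1-{3-methoxy-4-[(triisopropylsilyl)oxy]phenyl}propane-1,3-diol
Conditions: LiBH4, H2O (1 equiv), THF, 0 °C
Reagents that add atoms: none
Why: Reductive removal of the auxiliary with LiBH4 gives the 1,3-diol with both stereocentres untouched, the mild hydride conditions being chosen to avoid retro-aldol cleavage.

Step 21
Reactants: 32 (1S,2S)-2-{5-bromo-3-methoxy-2-[(triisopropylsilyl)oxy]phenyl}-1-{3-methoxy-4-[(triisopropylsilyl)oxy]phenyl}propane-1,3-diol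
Product: 33 (1S,2S)-2-{5-bromo-3-methoxy-2-[(triisopropylsilyl)oxy]phenyl}-1,3-bis{[tert-butyl(dimethyl)silyl]oxy}-1-{3-methoxy-4-[(triisopropylsilyl)oxy]phenyl}propane
Conditions: t-BuMe2SiOTf, 2,6-lutidine, CH2Cl2, −78 → 0 °C
Reagents that add atoms: tert-butyldimethylsilyl trifluoromethanesulfonate, CC(C)(C)[Si](C)(C)OS(=O)(=O)C(F)(F)F
Why: Silylation with the silyl triflate and a hindered base protects the primary and the hindered secondary benzylic hydroxyl in one operation as ethers that are stable to organolithium and amide bases.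

Step 22
Reactants: 33 (1S,2S)-2-{5-bromo-3-methoxy-2-[(triisopropylsilyl)oxy]phenyl}-1,3-bis{[tert-butyl(dimethyl)silyl]oxy}-1-{3-methoxy-4-[(triisopropylsilyl)oxy]phenyl}propane
Product: 35 {3-[(1S,2S)-1,3-bis{[tert-butyl(dimethyl)silyl]oxy}-1-{3-methoxy-4-[(triisopropylsilyl)oxy]phenyl}propan-2-yl]-5-methoxy-4-[(triisopropylsilyl)oxy]phenyl}methanol, via aldehyde 34 (not isolated)
Conditions: n-BuLi, THF, −78 °C; DMF, −78 → 0 °C; then MeOH, NaBH4, 0 °C
Reagents that add atoms: N,N-dimethylformamide, CN(C)C=O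
Why: Bromine–lithium exchange at the unhindered ring B position para to the silyloxy group, formylation with DMF (Bouveault aldehyde synthesis) and borohydride reduction in the same flask give the benzylic alcohol, all silyl ethers being stable to these reagents at low temperature.

Step 23
Reactants: 35 {3-[(1S,2S)-1,3-bis{[tert-butyl(dimethyl)silyl]oxy}-1-{3-methoxy-4-[(triisopropylsilyl)oxy]phenyl}propan-2-yl]-5-methoxy-4-[(triisopropylsilyl)oxy]phenyl}methanol
Product: 36 (1S,2S)-2-{5-(bromomethyl)-3-methoxy-2-[(triisopropylsilyl)oxy]phenyl}-1,3-bis{[tert-butyl(dimethyl)silyl]oxy}-1-{3-methoxy-4-[(triisopropylsilyl)oxy]phenyl}propane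
Conditions: CBr4, PPh3, 2,6-lutidine, CH2Cl2, 0 °C
Reagents that add atoms: tetrabromomethane, BrC(Br)(Br)Br
Why: Appel bromination of the primary benzylic alcohol is fast at 0 °C and buffered by the pyridine base, so the silyl ethers should survive and the labile bromide can be used directly.

Step 24
Reactants: 26 (4R)-4-{[(2S,3R)-7-methoxy-2-{3-methoxy-4-[(triisopropylsilyl)oxy]phenyl}-3-{[(triisopropylsilyl)oxy]methyl}-2,3-dihydro-1-benzofuran-5-yl]methyl}oxolan-2-one; 36 (1S,2S)-2-{5-(bromomethyl)-3-methoxy-2-[(triisopropylsilyl)oxy]phenyl}-1,3-bis{[tert-butyl(dimethyl)silyl]oxy}-1-{3-methoxy-4-[(triisopropylsilyl)oxy]phenyl}propane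
Product: 37 (3R,4R)-3-({3-[(1S,2S)-1,3-bis{[tert-butyl(dimethyl)silyl]oxy}-1-{3-methoxy-4-[(triisopropylsilyl)oxy]phenyl}propan-2-yl]-5-methoxy-4-[(triisopropylsilyl)oxy]phenyl}methyl)-4-{[(2S,3R)-7-methoxy-2-{3-methoxy-4-[(triisopropylsilyl)oxy]phenyl}-3-{[(triisopropylsilyl)oxy]methyl}-2,3-dihydro-1-benzofuran-5-yl]methyl}oxolan-2-one
Conditions: LiN(SiMe3)2, THF, −78 °C; then 36, DMPU, −78 → −30 °C
Reagents that add atoms: none
Why: Alkylation of the lithium enolate of a β-substituted γ-butyrolactone occurs anti to the β substituent, so the benzylic bromide should give the trans 3R,4R lactone that carries rings A/B on Cα and rings C/D on Cβ.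

Step 25
Reactants: 37 the hexasilyl ether named in step 24
Product: 38 (3R,4R)-3-{3-[(1S,2S)-1,3-dihydroxy-1-(4-hydroxy-3-methoxyphenyl)propan-2-yl]-4-hydroxy-5-methoxybenzyl}-4-{[(2S,3R)-2-(4-hydroxy-3-methoxyphenyl)-3-(hydroxymethyl)-7-methoxy-2,3-dihydro-1-benzofuran-5-yl]methyl}oxolan-2-one (CNP0186558.2)
Conditions: Bu4NF, AcOH, THF, 0 °C → rt
Reagents that add atoms: none
Why: Fluoride-mediated cleavage of all six silyl ethers (three aryl, three alkyl), buffered with acetic acid so that neither acid-promoted cyclisation of the ring A/B diol onto the ring B phenol nor base-promoted quinone methide formation should occur, releases the target.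

**Compound list**

1 | 5-bromo-2-hydroxy-3-methoxybenzaldehyde | COc1cc(Br)cc(C=O)c1O | starting material
2 | 5-bromo-3-methoxy-2-[(triisopropylsilyl)oxy]benzaldehyde | COc1cc(Br)cc(C=O)c1O[Si](C(C)C)(C(C)C)C(C)C | intermediate
3 | [4-bromo-2-methoxy-6-(2-methoxyethenyl)phenoxy]triisopropylsilane (E/Z mixture) | COC=Cc1cc(Br)cc(OC)c1O[Si](C(C)C)(C(C)C)C(C)C | intermediate
4 | 2-{5-bromo-3-methoxy-2-[(triisopropylsilyl)oxy]phenyl}acetaldehyde | O=CCc1cc(Br)cc(OC)c1O[Si](C(C)C)(C(C)C)C(C)C | intermediate (not isolated)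
5 | 2-{5-bromo-3-methoxy-2-[(triisopropylsilyl)oxy]phenyl}acetic acid | OC(=O)Cc1cc(Br)cc(OC)c1O[Si](C(C)C)(C(C)C)C(C)C | intermediate
6 | vanillin (4-hydroxy-3-methoxybenzaldehyde) | COc1cc(C=O)ccc1O | starting material
7 | 3-methoxy-4-[(triisopropylsilyl)oxy]benzaldehyde | COc1cc(C=O)ccc1O[Si](C(C)C)(C(C)C)C(C)C | intermediate
8 | {3-methoxy-4-[(triisopropylsilyl)oxy]phenyl}methanol | COc1cc(CO)ccc1O[Si](C(C)C)(C(C)C)C(C)C | intermediate
9 | methyl 2-{5-bromo-3-methoxy-2-[(triisopropylsilyl)oxy]phenyl}acetate | COC(=O)Cc1cc(Br)cc(OC)c1O[Si](C(C)C)(C(C)C)C(C)C | intermediate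
10 | methyl 2-(5-bromo-2-hydroxy-3-methoxyphenyl)acetate | COC(=O)Cc1cc(Br)cc(OC)c1O | intermediate
11 | methyl 2-[5-bromo-3-methoxy-2-({3-methoxy-4-[(triisopropylsilyl)oxy]phenyl}methoxy)phenyl]acetate | COC(=O)Cc1cc(Br)cc(OC)c1OCc1ccc(O[Si](C(C)C)(C(C)C)C(C)C)c(OC)c1 | intermediate
12 | methyl 2-[5-bromo-3-methoxy-2-({3-methoxy-4-[(triisopropylsilyl)oxy]phenyl}methoxy)phenyl]-2-diazoacetate | COC(=O)C(=[N+]=[N-])c1cc(Br)cc(OC)c1OCc1ccc(O[Si](C(C)C)(C(C)C)C(C)C)c(OC)c1 | intermediate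
13 | methyl (2S,3R)-5-bromo-7-methoxy-2-{3-methoxy-4-[(triisopropylsilyl)oxy]phenyl}-2,3-dihydro-1-benzofuran-3-carboxylate (cis) | Brc1cc(OC)c2c(c1)[C@@H](C(=O)OC)[C@@H](c1ccc(O[Si](C(C)C)(C(C)C)C(C)C)c(OC)c1)O2 | intermediate (not isolated)
14 | methyl (2S,3S)-5-bromo-7-methoxy-2-{3-methoxy-4-[(triisopropylsilyl)oxy]phenyl}-2,3-dihydro-1-benzofuran-3-carboxylate (trans) | Brc1cc(OC)c2c(c1)[C@H](C(=O)OC)[C@@H](c1ccc(O[Si](C(C)C)(C(C)C)C(C)C)c(OC)c1)O2 | intermediate
15 | [(2S,3R)-5-bromo-7-methoxy-2-{3-methoxy-4-[(triisopropylsilyl)oxy]phenyl}-2,3-dihydro-1-benzofuran-3-yl]methanol | Brc1cc(OC)c2c(c1)[C@H](CO)[C@@H](c1ccc(O[Si](C(C)C)(C(C)C)C(C)C)c(OC)c1)O2 | intermediate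
16 | (2S,3R)-5-bromo-7-methoxy-2-{3-methoxy-4-[(triisopropylsilyl)oxy]phenyl}-3-{[(triisopropylsilyl)oxy]methyl}-2,3-dihydro-1-benzofuran | Brc1cc(OC)c2c(c1)[C@H](CO[Si](C(C)C)(C(C)C)C(C)C)[C@@H](c1ccc(O[Si](C(C)C)(C(C)C)C(C)C)c(OC)c1)O2 | intermediate
17 | (2S,3R)-7-methoxy-2-{3-methoxy-4-[(triisopropylsilyl)oxy]phenyl}-3-{[(triisopropylsilyl)oxy]methyl}-2,3-dihydro-1-benzofuran-5-carbaldehyde | O=Cc1cc(OC)c2c(c1)[C@H](CO[Si](C(C)C)(C(C)C)C(C)C)[C@@H](c1ccc(O[Si](C(C)C)(C(C)C)C(C)C)c(OC)c1)O2 | intermediate (not isolated)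
18 | [(2S,3R)-7-methoxy-2-{3-methoxy-4-[(triisopropylsilyl)oxy]phenyl}-3-{[(triisopropylsilyl)oxy]methyl}-2,3-dihydro-1-benzofuran-5-yl]methanol | OCc1cc(OC)c2c(c1)[C@H](CO[Si](C(C)C)(C(C)C)C(C)C)[C@@H](c1ccc(O[Si](C(C)C)(C(C)C)C(C)C)c(OC)c1)O2 | intermediate
19 | (2S,3R)-5-(bromomethyl)-7-methoxy-2-{3-methoxy-4-[(triisopropylsilyl)oxy]phenyl}-3-{[(triisopropylsilyl)oxy]methyl}-2,3-dihydro-1-benzofuran | BrCc1cc(OC)c2c(c1)[C@H](CO[Si](C(C)C)(C(C)C)C(C)C)[C@@H](c1ccc(O[Si](C(C)C)(C(C)C)C(C)C)c(OC)c1)O2 | intermediate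
20 | 4-(tert-butoxy)-4-oxobutanoic acid | CC(C)(C)OC(=O)CCC(=O)O | starting material
21 | (4R)-4-benzyl-1,3-oxazolidin-2-one | O=C1N[C@H](Cc2ccccc2)CO1 | starting material
22 | 4-(tert-butoxy)-4-oxobutanoic pivalic anhydride | CC(C)(C)OC(=O)CCC(=O)OC(=O)C(C)(C)C | intermediate (not isolated)
23 | tert-butyl 4-[(4R)-4-benzyl-2-oxo-1,3-oxazolidin-3-yl]-4-oxobutanoate | CC(C)(C)OC(=O)CCC(=O)N1[C@H](Cc2ccccc2)COC1=O | intermediate
24 | tert-butyl (3R)-4-[(4R)-4-benzyl-2-oxo-1,3-oxazolidin-3-yl]-3-{[(2S,3R)-7-methoxy-2-{3-methoxy-4-[(triisopropylsilyl)oxy]phenyl}-3-{[(triisopropylsilyl)oxy]methyl}-2,3-dihydro-1-benzofuran-5-yl]methyl}-4-oxobutanoate | CC(C)(C)OC(=O)C[C@@H](Cc1cc(OC)c2c(c1)[C@H](CO[Si](C(C)C)(C(C)C)C(C)C)[C@@H](c1ccc(O[Si](C(C)C)(C(C)C)C(C)C)c(OC)c1)O2)C(=O)N1[C@H](Cc2ccccc2)COC1=O | intermediate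
25 | tert-butyl (3R)-3-(hydroxymethyl)-4-[(2S,3R)-7-methoxy-2-{3-methoxy-4-[(triisopropylsilyl)oxy]phenyl}-3-{[(triisopropylsilyl)oxy]methyl}-2,3-dihydro-1-benzofuran-5-yl]butanoate | CC(C)(C)OC(=O)C[C@@H](Cc1cc(OC)c2c(c1)[C@H](CO[Si](C(C)C)(C(C)C)C(C)C)[C@@H](c1ccc(O[Si](C(C)C)(C(C)C)C(C)C)c(OC)c1)O2)CO | intermediate (not isolated)
26 | (4R)-4-{[(2S,3R)-7-methoxy-2-{3-methoxy-4-[(triisopropylsilyl)oxy]phenyl}-3-{[(triisopropylsilyl)oxy]methyl}-2,3-dihydro-1-benzofuran-5-yl]methyl}oxolan-2-one | O=C1OC[C@H](Cc2cc(OC)c3c(c2)[C@H](CO[Si](C(C)C)(C(C)C)C(C)C)[C@@H](c2ccc(O[Si](C(C)C)(C(C)C)C(C)C)c(OC)c2)O3)C1 | intermediate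
27 | (4S)-4-benzyl-1,3-oxazolidin-2-one | O=C1N[C@@H](Cc2ccccc2)CO1 | starting material
28 | 2-{5-bromo-3-methoxy-2-[(triisopropylsilyl)oxy]phenyl}acetic pivalic anhydride | CC(C)(C)C(=O)OC(=O)Cc1cc(Br)cc(OC)c1O[Si](C(C)C)(C(C)C)C(C)C | intermediate (not isolated)
29 | (4S)-4-benzyl-3-(2-{5-bromo-3-methoxy-2-[(triisopropylsilyl)oxy]phenyl}acetyl)-1,3-oxazolidin-2-one | O=C(Cc1cc(Br)cc(OC)c1O[Si](C(C)C)(C(C)C)C(C)C)N1[C@@H](Cc2ccccc2)COC1=O | intermediate
30 | (4S)-4-benzyl-3-[(2R,3S)-2-{5-bromo-3-methoxy-2-[(triisopropylsilyl)oxy]phenyl}-3-{3-methoxy-4-[(triisopropylsilyl)oxy]phenyl}-3-[(trimethylsilyl)oxy]propanoyl]-1,3-oxazolidin-2-one | COc1cc([C@@H](O[Si](C)(C)C)[C@H](C(=O)N2[C@@H](Cc3ccccc3)COC2=O)c2cc(Br)cc(OC)c2O[Si](C(C)C)(C(C)C)C(C)C)ccc1O[Si](C(C)C)(C(C)C)C(C)C | intermediate (not isolated)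
31 | (4S)-4-benzyl-3-[(2R,3S)-2-{5-bromo-3-methoxy-2-[(triisopropylsilyl)oxy]phenyl}-3-hydroxy-3-{3-methoxy-4-[(triisopropylsilyl)oxy]phenyl}propanoyl]-1,3-oxazolidin-2-one | COc1cc([C@@H](O)[C@H](C(=O)N2[C@@H](Cc3ccccc3)COC2=O)c2cc(Br)cc(OC)c2O[Si](C(C)C)(C(C)C)C(C)C)ccc1O[Si](C(C)C)(C(C)C)C(C)C | intermediate
32 | (1S,2S)-2-{5-bromo-3-methoxy-2-[(triisopropylsilyl)oxy]phenyl}-1-{3-methoxy-4-[(triisopropylsilyl)oxy]phenyl}propane-1,3-diol | COc1cc([C@@H](O)[C@H](CO)c2cc(Br)cc(OC)c2O[Si](C(C)C)(C(C)C)C(C)C)ccc1O[Si](C(C)C)(C(C)C)C(C)C | intermediate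
33 | (1S,2S)-2-{5-bromo-3-methoxy-2-[(triisopropylsilyl)oxy]phenyl}-1,3-bis{[tert-butyl(dimethyl)silyl]oxy}-1-{3-methoxy-4-[(triisopropylsilyl)oxy]phenyl}propane | COc1cc([C@@H](O[Si](C)(C)C(C)(C)C)[C@H](CO[Si](C)(C)C(C)(C)C)c2cc(Br)cc(OC)c2O[Si](C(C)C)(C(C)C)C(C)C)ccc1O[Si](C(C)C)(C(C)C)C(C)C | intermediate
34 | 3-[(1S,2S)-1,3-bis{[tert-butyl(dimethyl)silyl]oxy}-1-{3-methoxy-4-[(triisopropylsilyl)oxy]phenyl}propan-2-yl]-5-methoxy-4-[(triisopropylsilyl)oxy]benzaldehyde | COc1cc([C@@H](O[Si](C)(C)C(C)(C)C)[C@H](CO[Si](C)(C)C(C)(C)C)c2cc(C=O)cc(OC)c2O[Si](C(C)C)(C(C)C)C(C)C)ccc1O[Si](C(C)C)(C(C)C)C(C)C | intermediate (not isolated)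
35 | {3-[(1S,2S)-1,3-bis{[tert-butyl(dimethyl)silyl]oxy}-1-{3-methoxy-4-[(triisopropylsilyl)oxy]phenyl}propan-2-yl]-5-methoxy-4-[(triisopropylsilyl)oxy]phenyl}methanol | COc1cc([C@@H](O[Si](C)(C)C(C)(C)C)[C@H](CO[Si](C)(C)C(C)(C)C)c2cc(CO)cc(OC)c2O[Si](C(C)C)(C(C)C)C(C)C)ccc1O[Si](C(C)C)(C(C)C)C(C)C | intermediate
36 | (1S,2S)-2-{5-(bromomethyl)-3-methoxy-2-[(triisopropylsilyl)oxy]phenyl}-1,3-bis{[tert-butyl(dimethyl)silyl]oxy}-1-{3-methoxy-4-[(triisopropylsilyl)oxy]phenyl}propane | COc1cc([C@@H](O[Si](C)(C)C(C)(C)C)[C@H](CO[Si](C)(C)C(C)(C)C)c2cc(CBr)cc(OC)c2O[Si](C(C)C)(C(C)C)C(C)C)ccc1O[Si](C(C)C)(C(C)C)C(C)C | intermediate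
37 | (3R,4R)-3-({3-[(1S,2S)-1,3-bis{[tert-butyl(dimethyl)silyl]oxy}-1-{3-methoxy-4-[(triisopropylsilyl)oxy]phenyl}propan-2-yl]-5-methoxy-4-[(triisopropylsilyl)oxy]phenyl}methyl)-4-{[(2S,3R)-7-methoxy-2-{3-methoxy-4-[(triisopropylsilyl)oxy]phenyl}-3-{[(triisopropylsilyl)oxy]methyl}-2,3-dihydro-1-benzofuran-5-yl]methyl}oxolan-2-one | COc1cc([C@@H](O[Si](C)(C)C(C)(C)C)[C@H](CO[Si](C)(C)C(C)(C)C)c2cc(C[C@H]3C(=O)OC[C@@H]3Cc3cc(OC)c4c(c3)[C@H](CO[Si](C(C)C)(C(C)C)C(C)C)[C@@H](c3ccc(O[Si](C(C)C)(C(C)C)C(C)C)c(OC)c3)O4)cc(OC)c2O[Si](C(C)C)(C(C)C)C(C)C)ccc1O[Si](C(C)C)(C(C)C)C(C)C | intermediate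
38 | (3R,4R)-3-{3-[(1S,2S)-1,3-dihydroxy-1-(4-hydroxy-3-methoxyphenyl)propan-2-yl]-4-hydroxy-5-methoxybenzyl}-4-{[(2S,3R)-2-(4-hydroxy-3-methoxyphenyl)-3-(hydroxymethyl)-7-methoxy-2,3-dihydro-1-benzofuran-5-yl]methyl}oxolan-2-one | COc1cc([C@@H](O)[C@H](CO)c2cc(C[C@H]3C(=O)OC[C@@H]3Cc3cc(OC)c4c(c3)[C@H](CO)[C@@H](c3ccc(O)c(OC)c3)O4)cc(OC)c2O)ccc1O | target

**Step count and risks**

Total steps: 25. Longest linear sequence: 16 steps (from 1 through steps 1–3, 6–14, 16, 17, 24 and 25).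

Most likely to fail, step 10. The insertion may lose enantiocontrol if it becomes stepwise, by hydride transfer to the carbene and collapse of a benzylic cation stabilised by the silyloxy ring D. The later cis-to-trans equilibration may also be accompanied by base-induced opening of the furan ring. The fallback closes the ring by O1–C2 bond formation instead; it sets out from 29 and 7 and comes back to the route at 16. Imide 29 would be converted with Bu2BOTf and i-Pr2NEt into its Z boron enolate and added to aldehyde 7 (Evans syn aldol, CH2Cl2, −78 °C) to give the syn aldol adduct F1. In F1 the (S)-auxiliary fixes the carbon that becomes C3, and the carbinol configuration is of no consequence. LiBH4 would then give the diol F2, and Bu4NF/AcOH would free both phenols to give the tetraol F3. Catalytic p-TsOH in CH2Cl2 would ionise the para-hydroxybenzylic alcohol to a quinone methide that the ring C phenol traps, giving the more stable trans dihydrobenzofuran phenol alcohol F4, with C2 set by C3. Silylation of both hydroxyl groups of F4 with i-Pr3SiCl and imidazole should give 16.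

Second, step 19. Addition of the hindered α-aryl magnesium enolate to the electron-rich aldehyde may be slow and reversible, so that conversion stalls or the anti selectivity erodes. The fallback draws the anti relationship from a closed allylboration transition state; it sets out from 2 and 7 and comes back at 32. Aldehyde 2 would be olefinated with Cl2CHBpin, CrCl2 and LiI (Takai-type boron olefination) to the E alkenylboronate F5. Matteson homologation with chloromethyllithium (ICH2Cl, n-BuLi, −78 °C) would give the E allylboronate F6. F6 would be added to aldehyde 7 under a chiral phosphoric acid of the TRIP type (the enantiomer that gives the 1S carbinol); the chair transition state of the E boronate delivers the anti homoallylic alcohol F7. Ozonolysis (O3, CH2Cl2–MeOH, −78 °C) would give the hydroxy aldehyde F8, which NaBH4 reduces in the same flask to diol 32.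

Third, step 24. The electron-rich benzylic bromide may ionise or decompose faster than the hindered lactone enolate attacks it, or the product may be alkylated a second time. The fallback forms the bond by aldol addition and removes the benzylic oxygen afterwards; it sets out from 26 and from aldehyde 34 (isolated from step 22 by leaving out the borohydride) and comes back at 37. The lithium enolate of 26 would add to 34 anti to the β substituent to give the hydroxy lactone F9 as a mixture of carbinol epimers. Mesylation (MsCl, Et3N) would give the mesylate F10, and elimination with DBU the α-arylidene lactone F11. Conjugate reduction with LiBH(s-Bu)3 at −78 °C would give the lactone enolate, whose kinetic protonation yields in part the cis lactone F12. Equilibration of the α centre with DBU should then converge on the trans lactone 37.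

Further compounds

F1 | step 10 | (4S)-4-benzyl-3-[(2S,3S)-2-{5-bromo-3-methoxy-2-[(triisopropylsilyl)oxy]phenyl}-3-hydroxy-3-{3-methoxy-4-[(triisopropylsilyl)oxy]phenyl}propanoyl]-1,3-oxazolidin-2-one | COc1cc([C@@H](O)[C@@H](C(=O)N2[C@@H](Cc3ccccc3)COC2=O)c2cc(Br)cc(OC)c2O[Si](C(C)C)(C(C)C)C(C)C)ccc1O[Si](C(C)C)(C(C)C)C(C)C
F2 | step 10 | (1S,2R)-2-{5-bromo-3-methoxy-2-[(triisopropylsilyl)oxy]phenyl}-1-{3-methoxy-4-[(triisopropylsilyl)oxy]phenyl}propane-1,3-diol | COc1cc([C@@H](O)[C@@H](CO)c2cc(Br)cc(OC)c2O[Si](C(C)C)(C(C)C)C(C)C)ccc1O[Si](C(C)C)(C(C)C)C(C)C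
F3 | step 10 | (1S,2R)-2-(5-bromo-2-hydroxy-3-methoxyphenyl)-1-(4-hydroxy-3-methoxyphenyl)propane-1,3-diol | COc1cc([C@@H](O)[C@@H](CO)c2cc(Br)cc(OC)c2O)ccc1O
F4 | step 10 | 4-[(2S,3R)-5-bromo-3-(hydroxymethyl)-7-methoxy-2,3-dihydro-1-benzofuran-2-yl]-2-methoxyphenol | Brc1cc(OC)c2c(c1)[C@H](CO)[C@@H](c1ccc(O)c(OC)c1)O2
F5 | step 19 | 2-[(E)-2-{5-bromo-3-methoxy-2-[(triisopropylsilyl)oxy]phenyl}ethenyl]-4,4,5,5-tetramethyl-1,3,2-dioxaborolane | COc1cc(Br)cc(/C=C/B2OC(C)(C)C(C)(C)O2)c1O[Si](C(C)C)(C(C)C)C(C)C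
F6 | step 19 | 2-[(2E)-3-{5-bromo-3-methoxy-2-[(triisopropylsilyl)oxy]phenyl}prop-2-en-1-yl]-4,4,5,5-tetramethyl-1,3,2-dioxaborolane | COc1cc(Br)cc(/C=C/CB2OC(C)(C)C(C)(C)O2)c1O[Si](C(C)C)(C(C)C)C(C)C
F7 | step 19 | (1S,2R)-2-{5-bromo-3-methoxy-2-[(triisopropylsilyl)oxy]phenyl}-1-{3-methoxy-4-[(triisopropylsilyl)oxy]phenyl}but-3-en-1-ol | COc1cc([C@@H](O)[C@H](C=C)c2cc(Br)cc(OC)c2O[Si](C(C)C)(C(C)C)C(C)C)ccc1O[Si](C(C)C)(C(C)C)C(C)C
F8 | step 19 | (2R,3S)-2-{5-bromo-3-methoxy-2-[(triisopropylsilyl)oxy]phenyl}-3-hydroxy-3-{3-methoxy-4-[(triisopropylsilyl)oxy]phenyl}propanal | COc1cc([C@@H](O)[C@H](C=O)c2cc(Br)cc(OC)c2O[Si](C(C)C)(C(C)C)C(C)C)ccc1O[Si](C(C)C)(C(C)C)C(C)C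
F9 | step 24 | (3S,4R)-3-[aryl(hydroxy)methyl] lactone from 26 and 34: compound 37 with a hydroxyl group on the ring B benzylic carbon (carbinol epimers) | COc1cc([C@@H](O[Si](C)(C)C(C)(C)C)[C@H](CO[Si](C)(C)C(C)(C)C)c2cc(C(O)[C@H]3C(=O)OC[C@@H]3Cc3cc(OC)c4c(c3)[C@H](CO[Si](C(C)C)(C(C)C)C(C)C)[C@@H](c3ccc(O[Si](C(C)C)(C(C)C)C(C)C)c(OC)c3)O4)cc(OC)c2O[Si](C(C)C)(C(C)C)C(C)C)ccc1O[Si](C(C)C)(C(C)C)C(C)C
F10 | step 24 | methanesulfonate of F9 (mesyloxy group on the ring B benzylic carbon) | COc1cc([C@@H](O[Si](C)(C)C(C)(C)C)[C@H](CO[Si](C)(C)C(C)(C)C)c2cc(C(OS(C)(=O)=O)[C@H]3C(=O)OC[C@@H]3Cc3cc(OC)c4c(c3)[C@H](CO[Si](C(C)C)(C(C)C)C(C)C)[C@@H](c3ccc(O[Si](C(C)C)(C(C)C)C(C)C)c(OC)c3)O4)cc(OC)c2O[Si](C(C)C)(C(C)C)C(C)C)ccc1O[Si](C(C)C)(C(C)C)C(C)C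
F11 | step 24 | (4R)-3-arylidene lactone: compound 37 with a C=C bond between lactone C3 and the ring B benzylic carbon (E/Z) | COc1cc([C@@H](O[Si](C)(C)C(C)(C)C)[C@H](CO[Si](C)(C)C(C)(C)C)c2cc(C=C3C(=O)OC[C@@H]3Cc3cc(OC)c4c(c3)[C@H](CO[Si](C(C)C)(C(C)C)C(C)C)[C@@H](c3ccc(O[Si](C(C)C)(C(C)C)C(C)C)c(OC)c3)O4)cc(OC)c2O[Si](C(C)C)(C(C)C)C(C)C)ccc1O[Si](C(C)C)(C(C)C)C(C)C
F12 | step 24 | (3S,4R) cis epimer of 37 at lactone C3 | COc1cc([C@@H](O[Si](C)(C)C(C)(C)C)[C@H](CO[Si](C)(C)C(C)(C)C)c2cc(C[C@@H]3C(=O)OC[C@@H]3Cc3cc(OC)c4c(c3)[C@H](CO[Si](C(C)C)(C(C)C)C(C)C)[C@@H](c3ccc(O[Si](C(C)C)(C(C)C)C(C)C)c(OC)c3)O4)cc(OC)c2O[Si](C(C)C)(C(C)C)C(C)C)ccc1O[Si](C(C)C)(C(C)C)C(C)C
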